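The 2,4,5-trisubstituted imidazole is cut at C4–C5 and C2–N3. Its N1–C5(CH3) unit is alanine minus the carboxyl group, C2 with its acetoxybutyl chain is an acyl carbon, and C4–N3 with the arylethyl arm is an aldimine. One operation therefore builds the whole ring: the mesoionic oxazolium-5-olate (münchnone) of an N-acyl-N-benzyl alanine adds across an N-tosyl aldimine, and loss of CO2 and p-toluenesulfinic acid aromatises the adduct. The precursor is N-(5-acetoxypentanoyl)-N-(2,4-dimethoxybenzyl)alanine, dehydrated by a carbodiimide in the presence of the imine from 3-(3,4-dimethoxyphenyl)propanal; the benzyl group is removed by acid at the end.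

Key step: step 8

Assumption: L-alanine benzyl ester 1 is used as the free base, liberated from its commercial hydrochloride by a bicarbonate wash just before step 1 (not counted as a step).

Step 1
Reactants: 1 L-alanine benzyl ester; 2 2,4-dimethoxybenzaldehyde
Product: 4 benzyl N-(2,4-dimethoxybenzyl)-L-alaninate, via aldimine 3 (not isolated)
Conditions: 2 (1.0 equiv), NaBH(OAc)3 (1.4 equiv), ClCH2CH2Cl, rt
Reagents that add atoms: none
Why: Reductive amination should stop at mono-benzylation because the electron-rich aldehyde condenses to aldimine 3, which NaBH(OAc)3 reduces faster than the aldehyde, and the α-branched secondary amine formed is too hindered to react again; the stereocentre is not touched.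

Step 2
Reactants: 5 δ-valerolactone
Product: 7 5-acetoxypentanoic acid, via sodium 5-hydroxypentanoate 6 (not isolated)
Conditions: NaOH (1.0 equiv), H2O, 70 °C, evaporate to dryness; then Ac2O (3 equiv), pyridine, DMAP (5 mol %), 0 °C → rt; H2O quench, cold 1 M HCl to pH 3
Reagents that add atoms: sodium hydroxide [Na+].[OH-]; acetic anhydride CC(=O)OC(C)=O
Why: Lactone saponification followed by DMAP-catalysed O-acetylation should give the acetoxy acid, because any mixed anhydride at the carboxylate is hydrolysed on quenching and the acetylated hydroxyl can no longer relactonise on acidification.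

Step 3
Reactants: 4 benzyl N-(2,4-dimethoxybenzyl)-L-alaninate; 7 5-acetoxypentanoic acid
Product: 9 benzyl N-(5-acetoxypentanoyl)-N-(2,4-dimethoxybenzyl)-L-alaninate, via 5-acetoxypentanoyl chloride 8 (not isolated)
Conditions: 7, (COCl)2 (1.2 equiv), DMF (cat.), CH2Cl2, 0 °C → rt, evaporate; then 4, Et3N (1.5 equiv), DMAP (10 mol %), CH2Cl2, 0 °C → rt
Reagents that add atoms: none
Why: Acid chloride formation under Vilsmeier catalysis and DMAP-assisted N-acylation should work because an acid chloride is reactive enough for the hindered secondary amine while acetate and benzyl ester are inert, and any epimerisation is harmless since this centre becomes sp2 in step 8.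

Step 4
Reactants: 9 benzyl N-(5-acetoxypentanoyl)-N-(2,4-dimethoxybenzyl)-L-alaninate
Product: 10 (S)-N-(5-acetoxypentanoyl)-N-(2,4-dimethoxybenzyl)alanine
Conditions: H2 (1 atm), 10% Pd/C, EtOAc, rt
Reagents that add atoms: none
Why: Catalytic hydrogenolysis should cleave only the benzyl ester, because its benzylic C–O bond reacts far faster than the C–N bond of an N-benzyl tertiary amide, and acetate and aryl ethers are inert to H2 over Pd/C.

Step 5
Reactants: 11 3-(3,4-dimethoxyphenyl)propan-1-ol
Product: 12 3-(3,4-dimethoxyphenyl)propanal
Conditions: TEMPO (10 mol %), PhI(OAc)2 (1.1 equiv), CH2Cl2, rt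
Reagents that add atoms: none
Why: Oxoammonium (TEMPO) oxidation with PhI(OAc)2 as terminal oxidant should stop at the aldehyde in the absence of water and leaves the dimethoxyarene untouched.

Step 6
Reactants: 12 3-(3,4-dimethoxyphenyl)propanal
Product: 13 N-[3-(3,4-dimethoxyphenyl)-1-(4-methylbenzenesulfonyl)propyl]-4-methylbenzenesulfonamide (racemic)
Conditions: TsNH2 (1.0 equiv), TolSO2Na (1.1 equiv), HCO2H/H2O 1:1, rt, 24 h; filter the precipitate
Reagents that add atoms: p-toluenesulfonamide Cc1ccc(cc1)S(N)(=O)=O; sodium p-toluenesulfinate Cc1ccc(cc1)S(=O)[O-].[Na+]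
Why: In this three-component Mannich-type condensation the N-sulfonyliminium ion formed in aqueous formic acid is captured at carbon by sulfinate, and crystallisation of the α-amido sulfone drives the equilibrium and stores the enolisable imine in bench-stable form.

Step 7
Reactants: 13 N-[3-(3,4-dimethoxyphenyl)-1-(4-methylbenzenesulfonyl)propyl]-4-methylbenzenesulfonamide
Product: 14 (E)-N-[3-(3,4-dimethoxyphenyl)propylidene]-4-methylbenzenesulfonamide
Conditions: sat. aq NaHCO3/CH2Cl2, rt, 2 h; separate, dry (Na2SO4), concentrate below 25 °C, use at once (2 equiv relative to 10)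
Reagents that add atoms: none
Why: Base-induced elimination of sulfinate from the sulfonamide anion (E1cB) in a two-phase system should release the imine into CH2Cl2 while the sulfinate passes into water, so the enolisable imine never meets a soluble base; the E isomer is the thermodynamic one.

Step 8
Reactants: 10 (S)-N-(5-acetoxypentanoyl)-N-(2,4-dimethoxybenzyl)alanine; 14 (E)-N-[3-(3,4-dimethoxyphenyl)propylidene]-4-methylbenzenesulfonamide
Product: 17 4-{1-(2,4-dimethoxybenzyl)-4-[2-(3,4-dimethoxyphenyl)ethyl]-5-methyl-1H-imidazol-2-yl}butyl acetate, via münchnone 15 (not isolated), via bicyclic cycloadduct 16 (not isolated)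
Conditions: 14 (2.0 equiv), N,N'-diisopropylcarbodiimide (1.3 equiv), 4 Å MS, CH2Cl2, 10 added over 2 h at 0 °C, then rt → 40 °C; aq NaHCO3 work-up
Reagents that add atoms: none
Why: The carbodiimide turns the carboxyl group of 10 into an O-acylisourea that the amide oxygen displaces, and loss of the α-proton gives the mesoionic oxazolium-5-olate 15, a masked cyclic azomethine ylide in which the former alanine carbon is sp2. Its two termini, the methyl-bearing carbon (nucleophilic, later C5) and the chain-bearing carbon (electrophilic, later C2), add across the C=N bond of 14 to give bicycle 16, which ejects CO2 by cycloreversion and then loses p-toluenesulfinic acid (N–S cleavage plus the hydrogen at C4) to reach the aromatic ring of 17. The closest known reaction type is the imidazole synthesis from carbodiimide-generated münchnones and N-sulfonyl aldimines, here stretched to an all-alkyl dipole and an enolisable imine. The single new ring, the imidazole, is closed by an intermolecular (3+2) dipolar cycloaddition that makes C4–C5 and C2–N3 together (concerted but asynchronous, so no endo-trig closure has to be invoked). No stereocentre is formed and the one in 10 is erased. The step needs regioselectivity (imine carbon to the methyl-bearing carbon) and chemoselectivity over self-condensation of 15; the first should follow from polarity matching between the enolate-like terminus of 15 and the sulfonyl-activated imine carbon, the second from generating 15 slowly in an excess of 14.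

Step 9
Reactants: 17 4-{1-(2,4-dimethoxybenzyl)-4-[2-(3,4-dimethoxyphenyl)ethyl]-5-methyl-1H-imidazol-2-yl}butyl acetate
Product: 18 O-acetylcypholophine, 4-{4-[2-(3,4-dimethoxyphenyl)ethyl]-5-methyl-1H-imidazol-2-yl}butyl acetate
Conditions: CF3CO2H, anisole (20 equiv), 70 °C; then aq NaHCO3
Reagents that add atoms: none
Why: In this acidolytic N-debenzylation (SN1 type) the imidazole protonated at N3 is a good leaving group, the N1–CH2 bond ionises to a benzyl cation stabilised by two methoxy groups that anisole captures by Friedel–Crafts alkylation, and the primary acetate, the aryl methyl ethers and the imidazole ring should survive anhydrous acid at this temperature.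

Compound list
1 | L-alanine benzyl ester, benzyl (S)-2-aminopropanoate | C[C@H](N)C(=O)OCc1ccccc1 | starting material
2 | 2,4-dimethoxybenzaldehyde | COc1ccc(C=O)c(OC)c1 | starting material
3 | benzyl (S)-2-{[(E)-(2,4-dimethoxyphenyl)methylidene]amino}propanoate (aldimine) | C[C@H](/N=C/c1ccc(OC)cc1OC)C(=O)OCc1ccccc1 | intermediate (not isolated)
4 | benzyl N-(2,4-dimethoxybenzyl)-L-alaninate | C[C@H](NCc1ccc(OC)cc1OC)C(=O)OCc1ccccc1 | intermediate
5 | δ-valerolactone | O=C1CCCCO1 | starting material
6 | sodium 5-hydroxypentanoate | [Na+].[O-]C(=O)CCCCO | intermediate (not isolated)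
7 | 5-acetoxypentanoic acid | CC(=O)OCCCCC(=O)O | intermediate
8 | 5-acetoxypentanoyl chloride | CC(=O)OCCCCC(Cl)=O | intermediate (not isolated)
9 | benzyl N-(5-acetoxypentanoyl)-N-(2,4-dimethoxybenzyl)-L-alaninate | C[C@H](N(Cc1ccc(OC)cc1OC)C(=O)CCCCOC(C)=O)C(=O)OCc1ccccc1 | intermediate
10 | (S)-N-(5-acetoxypentanoyl)-N-(2,4-dimethoxybenzyl)alanine | C[C@H](N(Cc1ccc(OC)cc1OC)C(=O)CCCCOC(C)=O)C(=O)O | intermediate
11 | 3-(3,4-dimethoxyphenyl)propan-1-ol | COc1ccc(CCCO)cc1OC | starting material
12 | 3-(3,4-dimethoxyphenyl)propanal | COc1ccc(CCC=O)cc1OC | intermediate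
13 | N-[3-(3,4-dimethoxyphenyl)-1-(4-methylbenzenesulfonyl)propyl]-4-methylbenzenesulfonamide (racemic) | COc1ccc(CCC(NS(=O)(=O)c2ccc(C)cc2)S(=O)(=O)c2ccc(C)cc2)cc1OC | intermediate
14 | (E)-N-[3-(3,4-dimethoxyphenyl)propylidene]-4-methylbenzenesulfonamide | COc1ccc(CC/C=N/S(=O)(=O)c2ccc(C)cc2)cc1OC | intermediate
15 | 2-(4-acetoxybutyl)-3-(2,4-dimethoxybenzyl)-4-methyl-1,3-oxazol-3-ium-5-olate (münchnone) | CC1=C([O-])OC(CCCCOC(C)=O)=[N+]1Cc1ccc(OC)cc1OC | intermediate (not isolated)
16 | 4-{7-(2,4-dimethoxybenzyl)-5-[2-(3,4-dimethoxyphenyl)ethyl]-4-methyl-3-oxo-6-tosyl-2-oxa-6,7-diazabicyclo[2.2.1]heptan-1-yl}butyl acetate (bicyclic cycloadduct, relative configuration not defined) | CC12C(=O)OC(CCCCOC(C)=O)(N1Cc1ccc(OC)cc1OC)N(S(=O)(=O)c1ccc(C)cc1)C2CCc1ccc(OC)c(OC)c1 | intermediate (not isolated)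
17 | 4-{1-(2,4-dimethoxybenzyl)-4-[2-(3,4-dimethoxyphenyl)ethyl]-5-methyl-1H-imidazol-2-yl}butyl acetate | COc1ccc(CCc2nc(CCCCOC(C)=O)n(Cc3ccc(OC)cc3OC)c2C)cc1OC | intermediate
18 | O-acetylcypholophine, 4-{4-[2-(3,4-dimethoxyphenyl)ethyl]-5-methyl-1H-imidazol-2-yl}butyl acetate (no stereocentre) | COc1ccc(CCc2nc(CCCCOC(C)=O)[nH]c2C)cc1OC | target

Total step count: 9.
Longest linear sequence: 5 steps (for example 5 → 7 → 9 → 10 → 17 → 18; the other two branches are equally long).

Steps most likely to fail

1. Step 8. The all-alkyl dipole may condense with itself or with its activated precursor before it meets the imine. The enolisable imine may tautomerise to the ene-sulfonamide, and the sulfinic acid set free may add back to the imine and withdraw it. The fallback uses known chemistry and no longer needs the imine. It sets out from acid 10. 3-(3,4-Dimethoxyphenyl)propanoic anhydride F1 is prepared from the commercial acid (COc1ccc(CCC(=O)O)cc1OC) with N,N'-dicyclohexylcarbodiimide (0.5 equiv) in CH2Cl2. Heating 10 with F1 (3 equiv), Et3N and DMAP (cat.) at 50 °C is a Dakin–West reaction: C-acylation at the alanine carbon and decarboxylation should give the α-(N-acylamino) ketone 5-{(2,4-dimethoxybenzyl)[5-(3,4-dimethoxyphenyl)-3-oxopentan-2-yl]amino}-5-oxopentyl acetate F2. Cyclocondensation of F2 with NH4OAc in AcOH at 110 °C should then give 17, with ammonia supplying N3, the ketone carbon becoming C4 and the amide carbon C2. The route is rejoined at 17, before step 9.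

2. Step 9. Heterolysis of the N1–benzyl bond may be slow, so that acid-catalysed acyl exchange at the acetate and benzylation of the veratryl ring by the liberated cation compete. The fallback gives up the selective deprotection and reinstalls the ester. It sets out from 17, which is heated in CF3CO2H with 5% CF3SO3H and anisole until debenzylation is complete, without regard for the ester. The crude product is stirred with K2CO3 in MeOH so that the acetate and any trifluoroacetate are methanolysed together, giving cypholophine, 4-{4-[2-(3,4-dimethoxyphenyl)ethyl]-5-methyl-1H-imidazol-2-yl}butan-1-ol F3. Acetylation of F3 with Ac2O in pyridine, followed by an aqueous methanolic NaHCO3 work-up that hydrolyses any labile N-acetylimidazole, should return the route at 18.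

3. Step 7. During the two-phase release and the concentration the imine may tautomerise, hydrolyse back to the aldehyde or oligomerise. The fallback makes the imine without base or water. It sets out from aldehyde 12. N-Sulfinyl-4-methylbenzenesulfonamide F4, prepared from TsNH2 and SOCl2 at reflux, is added in slight deficit to 12 in CH2Cl2 at rt. Addition across the C=O bond and cycloreversion with loss of SO2 should give 14 directly as an anhydrous solution, which enters step 8 without concentration. The deficit of F4 ensures that none of this reactive heterocumulene is left to compete for the dipole.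

Further compounds
F1 | step 8 | 3-(3,4-dimethoxyphenyl)propanoic anhydride | COc1ccc(CCC(=O)OC(=O)CCc2ccc(OC)c(OC)c2)cc1OC
F2 | step 8 | 5-{(2,4-dimethoxybenzyl)[5-(3,4-dimethoxyphenyl)-3-oxopentan-2-yl]amino}-5-oxopentyl acetate (racemic) | CC(N(Cc1ccc(OC)cc1OC)C(=O)CCCCOC(C)=O)C(=O)CCc1ccc(OC)c(OC)c1
F3 | step 9 | cypholophine, 4-{4-[2-(3,4-dimethoxyphenyl)ethyl]-5-methyl-1H-imidazol-2-yl}butan-1-ol | COc1ccc(CCc2nc(CCCCO)[nH]c2C)cc1OC
F4 | step 7 | N-sulfinyl-4-methylbenzenesulfonamide | Cc1ccc(S(=O)(=O)N=S=O)cc1
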